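The target is cut at its three ester C–O bonds into a cyclobutane triacid, made from a pyrrolidine by nitrogen extrusion and carrying three orthogonally masked carboxyl groups, and three molecules of 6-epi-incarvilline, attached one after another by Mitsunobu inversion. In the alkaloid, N2 of the piperidine ring lies between the methylene carbons C1 and C3; these are taken as the two alkene carbons of a cyclopentene fused at C4a/C7a to the cyclopentane ring. The key step cleaves that C=C bond of a cis-bicyclo[3.3.0]octenone with ozone and stitches C1 and C3 to methylamine by double reductive amination, so the five-membered carbocycle grows into the six-membered N-methylpiperidine in one flask.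

Key step: step 4

Remark: compounds 5 to 10 are racemates; each SMILES shows the enantiomer that step 6 retains.
Remark: 3-methoxy-4-(methoxymethoxy)benzaldehyde, tert-butyl but-2-ynoate and ethereal diazomethane (distilled beforehand from N-methyl-N-nitroso-4-toluenesulfonamide) are taken as available.
Remark: in step 11 the ligand antipode is the one that delivers the drawn enantiomer; (S) is assumed.
Remark: the three carboxyl groups of the cyclobutane are carried as a methyl, a 2-(trimethylsilyl)ethyl (TMSE) and a tert-butyl ester, so that each is set free alone and each esterification joins one alkaloid unit.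

Step 1
Reactants: 1 sodium cyclopentadienide; 2 2-chloropropanoyl chloride
Product: 5 rac-7-chloro-4,7-dimethylbicyclo[3.2.0]hept-2-en-6-one, via 5-methylcyclopenta-1,3-diene 3 (not isolated), via methylchloroketene 4 (not isolated)
Conditions: MeI, THF, −78 to −20 °C; then 2, Et3N, −20 to 0 °C
Reagents that add atoms: iodomethane (CI)
Why: C-methylation of the cyclopentadienide gives the 5-methyl diene, which is trapped below 0 °C, before 1,5-hydrogen shift, by the ketene from dehydrochlorination of 2 in a thermal ketene–alkene [2+2] cycloaddition; the ketene should add anti to the 5-methyl group with its carbonyl carbon at the diene terminus, which gives the cis ring fusion and puts the C4 methyl cis to the ring-fusion hydrogens.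

Step 2
Reactants: 5 rac-7-chloro-4,7-dimethylbicyclo[3.2.0]hept-2-en-6-one
Product: 6 rac-4-chloro-4,8-dimethyl-cis-bicyclo[3.3.0]oct-6-en-3-one
Conditions: CH2N2, Et2O/MeOH, 0 °C to rt
Reagents that add atoms: diazomethane (C=[N+]=[N-])
Why: diazomethane homologation of an α-chlorocyclobutanone (Tiffeneau–Demjanov-type 1,2-shift); the chlorinated α-carbon should not migrate, so CH2 enters between C=O and the ring-fusion carbon and no stereocenter is touched.

Step 3
Reactants: 6 rac-4-chloro-4,8-dimethyl-cis-bicyclo[3.3.0]oct-6-en-3-one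
Product: 7 rac-4,8-dimethyl-cis-bicyclo[3.3.0]oct-6-en-3-one
Conditions: Zn, AcOH, rt; then K2CO3, MeOH, rt
Reagents that add atoms: none
Why: reductive dechlorination of an α-chloro ketone through its zinc enolate; protonation and base equilibration should place the C4 methyl on the convex face, cis to the ring-fusion hydrogens, the more stable epimer of a cis-bicyclo[3.3.0]octanone.

Step 4
Reactants: 7 rac-4,8-dimethyl-cis-bicyclo[3.3.0]oct-6-en-3-one
Product: 9 rac-(4R,4aR,7R,7aS)-2,4,7-trimethyloctahydro-6H-cyclopenta[c]pyridin-6-one, via keto-dialdehyde 8 (not isolated)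
Conditions: O3, CH2Cl2/MeOH, NaHCO3, −78 °C; Me2S, −78 °C to rt; then MeNH2 (THF solution), AcOH, NaBH(OAc)3, ClCH2CH2Cl, 0 °C to rt (dialdehyde added to the amine/hydride mixture)
Reagents that add atoms: methylamine (CN)
Why: Ozone adds to the only C=C (C1=C3 in alkaloid numbering) by 1,3-dipolar cycloaddition, the ozonide fragments and is trapped by methanol, and Me2S reduces the peroxide to the 1,5-dialdehyde 8, an oxidised iridodial. Methylamine condenses with one formyl group, NaBH(OAc)3 reduces the iminium ion, and the secondary amine closes onto the second formyl group (6-exo-trig attack at the exocyclic C=O) to an endocyclic iminium ion that is reduced in turn, so the nitrogen atom is inserted between C1 and C3 and the five-membered carbocycle becomes the six-membered N-methylpiperidine. The closest known reaction type is the ozonolysis/double reductive amination ring expansion of cyclopentenes to piperidines, which also mirrors the biogenetic amination of iridodials. No stereocenter is created: C4, C4a, C7 and C7a are carried over from 7, where the cis ring fusion and the exo methyl groups fixed them. The step needs amination of the two aldehydes in the presence of the C6 ketone and no epimerisation α to the transient aldehydes (C4, C7a); the higher electrophilicity of aldehydes, the intramolecular second condensation, the hindered α-branched cyclopentanone, a hydride source that spares ketones and inverse addition at 0 °C should secure both.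

Step 5
Reactants: 9 rac-(4R,4aR,7R,7aS)-2,4,7-trimethyloctahydro-6H-cyclopenta[c]pyridin-6-one
Product: 10 rac-6-epi-incarvilline
Conditions: Li[HB(sec-Bu)3] (L-Selectride), THF, −78 °C; aqueous NaOH work-up
Reagents that add atoms: none
Why: diastereoselective ketone reduction by a bulky hydride, which should attack C6 from the face opposite the adjacent C7 methyl group, so the new hydroxyl stands cis to that methyl (6-epi configuration) as the later Mitsunobu inversions require.

Step 6
Reactants: 10 rac-6-epi-incarvilline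
Product: 11 6-epi-incarvilline
Conditions: Novozym 435 (immobilised Candida antarctica lipase B), vinyl acetate, tert-butyl methyl ether, 30 °C, stopped just past half conversion; chromatography
Reagents that add atoms: none
Why: lipase-catalysed kinetic resolution by acetylation; by the empirical large/medium substituent model for secondary alcohols (C7 side large, C5 side medium) the (6R) antipode should be acetylated and the (6S) alcohol 11 should remain.

Step 7
Reactants: 12 tert-butyl but-2-ynoate; 13 but-3-enylmagnesium bromide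
Product: 14 tert-butyl (E)-3-methylhepta-2,6-dienoate
Conditions: 13, CuBr·SMe2, THF, −40 °C; then 12, −78 °C; NH4Cl aq, −78 °C
Reagents that add atoms: none
Why: syn carbocupration of an ynoate (conjugate addition of an organocopper reagent) with protonation at low temperature; the butenyl group and the new vinylic hydrogen end up cis, which is the E enoate.

Step 8
Reactants: 15 methacryloyl chloride; 16 2-(trimethylsilyl)ethanol
Product: 17 2-(trimethylsilyl)ethyl methacrylate
Conditions: Et3N, DMAP (5 mol %), CH2Cl2, 0 °C to rt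
Reagents that add atoms: none
Why: DMAP-catalysed acylation of a primary alcohol by an acid chloride (nucleophilic acyl substitution), which installs the fluoride-labile ester on the future quaternary carboxyl group.

Step 9
Reactants: 14 tert-butyl (E)-3-methylhepta-2,6-dienoate; 17 2-(trimethylsilyl)ethyl methacrylate
Product: 18 8-tert-butyl 1-[2-(trimethylsilyl)ethyl] (2E,6E)-2,6-dimethylocta-2,6-dienedioate
Conditions: second-generation Hoveyda–Grubbs catalyst, 17 (excess), CH2Cl2, 40 °C
Reagents that add atoms: none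
Why: olefin cross-metathesis of a terminal alkene with a methacrylate, which should give the E trisubstituted enoate; the electron-poor trisubstituted enoate of 14 and the silyl ester should be inert to the catalyst.

Step 10
Reactants: 19 3-methoxy-4-(methoxymethoxy)benzaldehyde; 20 glycine methyl ester hydrochloride
Product: 21 methyl N-[3-methoxy-4-(methoxymethoxy)benzylidene]glycinate
Conditions: Et3N, MgSO4, CH2Cl2, rt
Reagents that add atoms: none
Why: condensation of an aryl aldehyde with a primary amine to the E aldimine, driven by the drying agent.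

Step 11
Reactants: 21 methyl N-[3-methoxy-4-(methoxymethoxy)benzylidene]glycinate; 18 8-tert-butyl 1-[2-(trimethylsilyl)ethyl] (2E,6E)-2,6-dimethylocta-2,6-dienedioate
Product: 23 2-methyl 4-[2-(trimethylsilyl)ethyl] (2R,3R,4R,5S)-3-[(E)-5-tert-butoxy-3-methyl-5-oxopent-3-enyl]-5-[3-methoxy-4-(methoxymethoxy)phenyl]-4-methylpyrrolidine-2,4-dicarboxylate, via kinetic 2,5-cis cycloadduct 22 (not isolated)
Conditions: [Cu(CH3CN)4]PF6 (10 mol %), (S)-DTBM-SEGPHOS (11 mol %), Et3N (20 mol %), THF, rt to 40 °C; then DBU, 45 °C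
Reagents that add atoms: none
Why: catalytic asymmetric 1,3-dipolar cycloaddition of an N-metalated azomethine ylide: the glycinate carbon should bond to the β-carbon of the α-methyl enoate (the β,β-disubstituted enoate is far less reactive), exo approach enforced by the bulky ligand on monovalent copper puts the C4 ester trans to the C5 aryl, the E alkene keeps the side chain trans to that ester, the ligand sets the absolute configuration, and DBU with the copper chelate then epimerises the only acidic stereocenter, C2, to the less crowded 2,3-trans isomer.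

Step 12
Reactants: 23 2-methyl 4-[2-(trimethylsilyl)ethyl] (2R,3R,4R,5S)-3-[(E)-5-tert-butoxy-3-methyl-5-oxopent-3-enyl]-5-[3-methoxy-4-(methoxymethoxy)phenyl]-4-methylpyrrolidine-2,4-dicarboxylate
Product: 24 3-methyl 1-[2-(trimethylsilyl)ethyl] (1R,2S,3S,4S)-4-[(E)-5-tert-butoxy-3-methyl-5-oxopent-3-enyl]-2-[3-methoxy-4-(methoxymethoxy)phenyl]-1-methylcyclobutane-1,3-dicarboxylate
Conditions: PhI(OH)OTs, H2NCO2NH4, CF3CH2OH, 80 °C
Reagents that add atoms: none
Why: stereoretentive ring contraction of a pyrrolidine by nitrogen extrusion: an iodonitrene aminates the ring nitrogen, oxidation gives the 1,1-diazene, dinitrogen leaves, and the singlet benzylic/α-ester 1,4-biradical should close the C2–C5 bond faster than it rotates, giving the all-trans cyclobutane.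

Step 13
Reactants: 24 3-methyl 1-[2-(trimethylsilyl)ethyl] (1R,2S,3S,4S)-4-[(E)-5-tert-butoxy-3-methyl-5-oxopent-3-enyl]-2-[3-methoxy-4-(methoxymethoxy)phenyl]-1-methylcyclobutane-1,3-dicarboxylate
Product: 25 1-[2-(trimethylsilyl)ethyl] hydrogen (1R,2S,3S,4S)-4-[(E)-5-tert-butoxy-3-methyl-5-oxopent-3-enyl]-2-[3-methoxy-4-(methoxymethoxy)phenyl]-1-methylcyclobutane-1,3-dicarboxylate (free acid at C3)
Conditions: LiOH, THF/MeOH/H2O, 0 °C to rt; then dilute HCl to pH 4, 0 °C
Reagents that add atoms: lithium hydroxide ([Li+].[OH-])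
Why: saponification should cleave only the methyl ester at C3, because the TMSE ester sits on a quaternary carbon and the tert-butyl ester resists hydroxide, and the all-trans C3 configuration is the thermodynamic one, so no epimerisation is expected.

Step 14
Reactants: 25 1-[2-(trimethylsilyl)ethyl] hydrogen (1R,2S,3S,4S)-4-[(E)-5-tert-butoxy-3-methyl-5-oxopent-3-enyl]-2-[3-methoxy-4-(methoxymethoxy)phenyl]-1-methylcyclobutane-1,3-dicarboxylate; 11 6-epi-incarvilline
Product: 26 3-[(4R,4aR,6R,7R,7aS)-2,4,7-trimethyloctahydro-1H-cyclopenta[c]pyridin-6-yl] 1-[2-(trimethylsilyl)ethyl] (1R,2S,3S,4S)-4-[(E)-5-tert-butoxy-3-methyl-5-oxopent-3-enyl]-2-[3-methoxy-4-(methoxymethoxy)phenyl]-1-methylcyclobutane-1,3-dicarboxylate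
Conditions: PPh3, DIAD, 11 (1.2 equiv), THF, 0 °C to rt
Reagents that add atoms: none
Why: Mitsunobu esterification: the C3 carboxylate displaces the alkoxyphosphonium ion of 11 by SN2 with inversion, turning the (6S) carbinol into the (6R) ester center of the target, and the tertiary amine is tolerated as in Mitsunobu reactions of amino alcohols.

Step 15
Reactants: 26 3-[(4R,4aR,6R,7R,7aS)-2,4,7-trimethyloctahydro-1H-cyclopenta[c]pyridin-6-yl] 1-[2-(trimethylsilyl)ethyl] (1R,2S,3S,4S)-4-[(E)-5-tert-butoxy-3-methyl-5-oxopent-3-enyl]-2-[3-methoxy-4-(methoxymethoxy)phenyl]-1-methylcyclobutane-1,3-dicarboxylate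
Product: 27 3-[(4R,4aR,6R,7R,7aS)-2,4,7-trimethyloctahydro-1H-cyclopenta[c]pyridin-6-yl] hydrogen (1R,2S,3S,4S)-4-[(E)-5-tert-butoxy-3-methyl-5-oxopent-3-enyl]-2-[3-methoxy-4-(methoxymethoxy)phenyl]-1-methylcyclobutane-1,3-dicarboxylate (free acid at C1)
Conditions: Bu4NF, THF, 0 °C to rt; then AcOH
Reagents that add atoms: none
Why: fluoride-induced β-elimination of the TMSE ester takes place at silicon, remote from the hindered carbonyl group, and should spare the alkyl esters, the MOM ether and the tertiary amine.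

Step 16
Reactants: 27 3-[(4R,4aR,6R,7R,7aS)-2,4,7-trimethyloctahydro-1H-cyclopenta[c]pyridin-6-yl] hydrogen (1R,2S,3S,4S)-4-[(E)-5-tert-butoxy-3-methyl-5-oxopent-3-enyl]-2-[3-methoxy-4-(methoxymethoxy)phenyl]-1-methylcyclobutane-1,3-dicarboxylate; 11 6-epi-incarvilline
Product: 28 bis[(4R,4aR,6R,7R,7aS)-2,4,7-trimethyloctahydro-1H-cyclopenta[c]pyridin-6-yl] (1R,2S,3S,4S)-4-[(E)-5-tert-butoxy-3-methyl-5-oxopent-3-enyl]-2-[3-methoxy-4-(methoxymethoxy)phenyl]-1-methylcyclobutane-1,3-dicarboxylate
Conditions: PPh3, DIAD, 11 (1.5 equiv), toluene, 0 to 50 °C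
Reagents that add atoms: none
Why: Mitsunobu esterification with SN2 inversion at C6 of 11; the quaternary carboxylate is the only acidic group present because the phenol is still a MOM ether, so the slow displacement by this hindered nucleophile has no competitor other than elimination.

Step 17
Reactants: 28 bis[(4R,4aR,6R,7R,7aS)-2,4,7-trimethyloctahydro-1H-cyclopenta[c]pyridin-6-yl] (1R,2S,3S,4S)-4-[(E)-5-tert-butoxy-3-methyl-5-oxopent-3-enyl]-2-[3-methoxy-4-(methoxymethoxy)phenyl]-1-methylcyclobutane-1,3-dicarboxylate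
Product: 29 (E)-5-[(1S,2R,3S,4S)-3-(4-hydroxy-3-methoxyphenyl)-2-methyl-2,4-bis(alkaloid-oxycarbonyl)cyclobutyl]-3-methylpent-2-enoic acid, the bis-alkaloid ester with free enoic acid and free phenol (configuration of every center as in 28)
Conditions: CF3CO2H/CH2Cl2/H2O, 0 °C to rt; then NaHCO3 aq to pH 7, extraction with CHCl3/i-PrOH
Reagents that add atoms: none
Why: acidolysis of the tert-butyl ester and of the aryl MOM acetal in one operation, with water trapping the cations; the secondary alkyl esters of the two alkaloid units and the protonated amines should be stable, and neutralisation frees the amino acid from trifluoroacetate.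

Step 18
Reactants: 29 bis-alkaloid ester with free enoic acid and free phenol; 11 6-epi-incarvilline
Product: 30 CNP0251577.2
Conditions: PPh3, DIAD, 11 (1.3 equiv), THF, 0 °C to rt
Reagents that add atoms: none
Why: Mitsunobu esterification with SN2 inversion at C6 of 11; the unhindered enoic acid should react in preference to the far less acidic phenol, and the E geometry of the enoate is not touched.

Compound list
1 | sodium cyclopentadienide | [Na+].c1cc[cH-]c1 | starting material
2 | 2-chloropropanoyl chloride | CC(Cl)C(Cl)=O | starting material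
3 | 5-methylcyclopenta-1,3-diene | CC1C=CC=C1 | intermediate
4 | methylchloroketene | CC(Cl)=C=O | intermediate
5 | rac-7-chloro-4,7-dimethylbicyclo[3.2.0]hept-2-en-6-one; cis-fused, 4-methyl anti to the four-membered ring, 7-methyl endo in the main C7 epimer (both epimers converge in step 3) | O=C1[C@H]2[C@H](C=C[C@@H]2C)[C@@]1(C)Cl | intermediate
6 | rac-4-chloro-4,8-dimethyl-cis-bicyclo[3.3.0]oct-6-en-3-one; 8-methyl cis to the ring-fusion hydrogens | O=C1C[C@H]2[C@H](C=C[C@@H]2C)[C@@]1(C)Cl | intermediate
7 | rac-4,8-dimethyl-cis-bicyclo[3.3.0]oct-6-en-3-one; both methyl groups exo, cis to the ring-fusion hydrogens | O=C1C[C@H]2[C@H](C=C[C@@H]2C)[C@H]1C | intermediate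
8 | rac-2-(2-formyl-3-methyl-4-oxocyclopentyl)propanal (keto-dialdehyde), configuration as in 7 | O=C1C[C@H]([C@@H](C)C=O)[C@H](C=O)[C@H]1C | intermediate
9 | rac-(4R,4aR,7R,7aS)-2,4,7-trimethyloctahydro-6H-cyclopenta[c]pyridin-6-one | O=C1C[C@H]2[C@H](CN(C)C[C@@H]2C)[C@H]1C | intermediate
10 | rac-6-epi-incarvilline, rac-(4R,4aR,6S,7R,7aS)-2,4,7-trimethyloctahydro-1H-cyclopenta[c]pyridin-6-ol | O[C@H]1C[C@H]2[C@H](CN(C)C[C@@H]2C)[C@H]1C | intermediate
11 | 6-epi-incarvilline, (4R,4aR,6S,7R,7aS)-2,4,7-trimethyloctahydro-1H-cyclopenta[c]pyridin-6-ol, single enantiomer | O[C@H]1C[C@H]2[C@H](CN(C)C[C@@H]2C)[C@H]1C | intermediate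
12 | tert-butyl but-2-ynoate | CC#CC(=O)OC(C)(C)C | starting material
13 | but-3-enylmagnesium bromide | C=CCC[Mg]Br | starting material
14 | tert-butyl (E)-3-methylhepta-2,6-dienoate | C=CCC/C(C)=C/C(=O)OC(C)(C)C | intermediate
15 | methacryloyl chloride | CC(=C)C(Cl)=O | starting material
16 | 2-(trimethylsilyl)ethanol | C[Si](C)(C)CCO | starting material
17 | 2-(trimethylsilyl)ethyl methacrylate | CC(=C)C(=O)OCC[Si](C)(C)C | intermediate
18 | 8-tert-butyl 1-[2-(trimethylsilyl)ethyl] (2E,6E)-2,6-dimethylocta-2,6-dienedioate | C[Si](C)(C)CCOC(=O)/C(C)=C/CC/C(C)=C/C(=O)OC(C)(C)C | intermediate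
19 | 3-methoxy-4-(methoxymethoxy)benzaldehyde | COCOc1ccc(C=O)cc1OC | starting material
20 | glycine methyl ester hydrochloride | Cl.NCC(=O)OC | starting material
21 | methyl N-[3-methoxy-4-(methoxymethoxy)benzylidene]glycinate (E imine) | COCOc1ccc(/C=N/CC(=O)OC)cc1OC | intermediate
22 | kinetic 2,5-cis cycloadduct, the (2S,3R,4R,5S) C2 epimer of 23 | COCOc1ccc([C@@H]2N[C@H](C(=O)OC)[C@H](CC/C(C)=C/C(=O)OC(C)(C)C)[C@@]2(C)C(=O)OCC[Si](C)(C)C)cc1OC | intermediate
23 | 2-methyl 4-[2-(trimethylsilyl)ethyl] (2R,3R,4R,5S)-3-[(E)-5-tert-butoxy-3-methyl-5-oxopent-3-enyl]-5-[3-methoxy-4-(methoxymethoxy)phenyl]-4-methylpyrrolidine-2,4-dicarboxylate; C4 ester trans to aryl and to side chain, C2 ester trans to both | COCOc1ccc([C@@H]2N[C@@H](C(=O)OC)[C@H](CC/C(C)=C/C(=O)OC(C)(C)C)[C@@]2(C)C(=O)OCC[Si](C)(C)C)cc1OC | intermediate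
24 | 3-methyl 1-[2-(trimethylsilyl)ethyl] (1R,2S,3S,4S)-4-[(E)-5-tert-butoxy-3-methyl-5-oxopent-3-enyl]-2-[3-methoxy-4-(methoxymethoxy)phenyl]-1-methylcyclobutane-1,3-dicarboxylate | COCOc1ccc([C@@H]2[C@@H](C(=O)OC)[C@H](CC/C(C)=C/C(=O)OC(C)(C)C)[C@@]2(C)C(=O)OCC[Si](C)(C)C)cc1OC | intermediate
25 | C3 monoacid of 24: 1-[2-(trimethylsilyl)ethyl] hydrogen (1R,2S,3S,4S)-4-[(E)-5-tert-butoxy-3-methyl-5-oxopent-3-enyl]-2-[3-methoxy-4-(methoxymethoxy)phenyl]-1-methylcyclobutane-1,3-dicarboxylate | COCOc1ccc([C@@H]2[C@@H](C(=O)O)[C@H](CC/C(C)=C/C(=O)OC(C)(C)C)[C@@]2(C)C(=O)OCC[Si](C)(C)C)cc1OC | intermediate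
26 | C3 alkaloid ester: 3-[(4R,4aR,6R,7R,7aS)-2,4,7-trimethyloctahydro-1H-cyclopenta[c]pyridin-6-yl] 1-[2-(trimethylsilyl)ethyl] ester, cyclobutane (1R,2S,3S,4S) as in 24 | COCOc1ccc([C@@H]2[C@@H](C(=O)O[C@@H]3C[C@H]4[C@H](CN(C)C[C@@H]4C)[C@H]3C)[C@H](CC/C(C)=C/C(=O)OC(C)(C)C)[C@@]2(C)C(=O)OCC[Si](C)(C)C)cc1OC | intermediate
27 | C1 acid of 26 (TMSE ester cleaved; C3 alkaloid ester, tert-butyl enoate and MOM ether retained) | COCOc1ccc([C@@H]2[C@@H](C(=O)O[C@@H]3C[C@H]4[C@H](CN(C)C[C@@H]4C)[C@H]3C)[C@H](CC/C(C)=C/C(=O)OC(C)(C)C)[C@@]2(C)C(=O)O)cc1OC | intermediate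
28 | C1,C3 bis-alkaloid ester with tert-butyl enoate and MOM ether | COCOc1ccc([C@@H]2[C@@H](C(=O)O[C@@H]3C[C@H]4[C@H](CN(C)C[C@@H]4C)[C@H]3C)[C@H](CC/C(C)=C/C(=O)OC(C)(C)C)[C@@]2(C)C(=O)O[C@@H]2C[C@H]3[C@H](CN(C)C[C@@H]3C)[C@H]2C)cc1OC | intermediate
29 | C1,C3 bis-alkaloid ester with free (E)-enoic acid and free phenol | COc1cc([C@@H]2[C@@H](C(=O)O[C@@H]3C[C@H]4[C@H](CN(C)C[C@@H]4C)[C@H]3C)[C@H](CC/C(C)=C/C(=O)O)[C@@]2(C)C(=O)O[C@@H]2C[C@H]3[C@H](CN(C)C[C@@H]3C)[C@H]2C)ccc1O | intermediate
30 | CNP0251577.2, the tris[(4R,4aR,6R,7R,7aS)-2,4,7-trimethyloctahydro-1H-cyclopenta[c]pyridin-6-yl] ester of (1R,2S,3S,4S)-4-[(E)-4-carboxy-3-methylbut-3-enyl]-2-(4-hydroxy-3-methoxyphenyl)-1-methylcyclobutane-1,3-dicarboxylic acid | COc1cc([C@@H]2[C@@H](C(=O)O[C@@H]3C[C@H]4[C@H](CN(C)C[C@@H]4C)[C@H]3C)[C@H](CC/C(C)=C/C(=O)O[C@@H]3C[C@H]4[C@H](CN(C)C[C@@H]4C)[C@H]3C)[C@@]2(C)C(=O)O[C@@H]2C[C@H]3[C@H](CN(C)C[C@@H]3C)[C@H]2C)ccc1O | target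

Total step count: 18. Longest linear sequence: 11 steps (steps 1 to 6, then 14 to 18).

Steps most likely to fail

1. Step 11. The trisubstituted enoate may react sluggishly, the dipolarophile may approach in the endo instead of the exo sense (ester cis to aryl), the ligand may discriminate the faces poorly, or the C2 epimerisation may stall. The fallback uses no dipolar cycloaddition; it sets out from 19 and 18 and comes back at 26. Compound 19 is olefinated with methyl (triphenylphosphoranylidene)acetate (Wittig reaction, toluene, 80 °C) to methyl (E)-3-[3-methoxy-4-(methoxymethoxy)phenyl]prop-2-enoate F1. Irradiation of F1 (450 nm, MeCN) with an excess of 18 and the triplet sensitiser [Ir(dF(CF3)ppy)2(dtbbpy)]PF6 should give, through the benzylic/tertiary α-ester 1,4-biradical, the head-to-tail all-trans [2+2] adduct as the racemate, that is 24 together with the antipode of 24 F2. The mixture is saponified as in step 13, which gives 25 and the antipodal acid F3, and esterified with 11 as in step 14, which gives 26 and the diastereomeric ester F4; F4 is removed by chromatography. Steps 11 and 12 are bypassed.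

2. Step 12. The 1,4-biradical may fragment by β-scission into a cinnamate and an enoate instead of closing, or trivalent iodine may oxidise the electron-rich arene. The fallback sets out from 23 and comes back at 24. N-Nitrosation (tert-butyl nitrite, CH2Cl2) gives the N-nitrosopyrrolidine F5, and reduction (Zn, AcOH) gives the N-aminopyrrolidine F6. Oxidation of F6 with HgO at −40 to 0 °C generates the same 1,1-diazene at low temperature and without trivalent iodine; loss of dinitrogen gives 24.

3. Step 16. The alkoxyphosphonium ion of 11 may eliminate faster than the hindered quaternary carboxylate displaces it, leaving unreacted acid. The fallback replaces SN2 inversion by acyl transfer with retention; it sets out from 11 and 27 and comes back at 28. Compound 11 is inverted at C6 (Mitsunobu reaction with 4-nitrobenzoic acid, PPh3, DIAD) to incarvilline 4-nitrobenzoate F7 and methanolysed (K2CO3, MeOH) to incarvilline F8. Compound 27 is converted under neutral conditions with 1-chloro-N,N,2-trimethylprop-1-en-1-amine (CH2Cl2, 0 °C) into the acid chloride of 27 F9, which acylates F8 (DMAP, Et3N, CH2Cl2, rt to 40 °C) to give 28; the MOM ether keeps the phenol out of the acylation.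

Further compounds
F1 | step 11 | methyl (E)-3-[3-methoxy-4-(methoxymethoxy)phenyl]prop-2-enoate | COCOc1ccc(/C=C/C(=O)OC)cc1OC
F2 | step 11 | antipode of 24 | COCOc1ccc([C@H]2[C@H](C(=O)OC)[C@@H](CC/C(C)=C/C(=O)OC(C)(C)C)[C@]2(C)C(=O)OCC[Si](C)(C)C)cc1OC
F3 | step 11 | antipode of 25 | COCOc1ccc([C@H]2[C@H](C(=O)O)[C@@H](CC/C(C)=C/C(=O)OC(C)(C)C)[C@]2(C)C(=O)OCC[Si](C)(C)C)cc1OC
F4 | step 11 | diastereomer of 26 with the antipodal cyclobutane core | COCOc1ccc([C@H]2[C@H](C(=O)O[C@@H]3C[C@H]4[C@H](CN(C)C[C@@H]4C)[C@H]3C)[C@@H](CC/C(C)=C/C(=O)OC(C)(C)C)[C@]2(C)C(=O)OCC[Si](C)(C)C)cc1OC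
F5 | step 12 | N-nitroso derivative of 23 | COCOc1ccc([C@@H]2N(N=O)[C@@H](C(=O)OC)[C@H](CC/C(C)=C/C(=O)OC(C)(C)C)[C@@]2(C)C(=O)OCC[Si](C)(C)C)cc1OC
F6 | step 12 | N-amino derivative of 23 | COCOc1ccc([C@@H]2N(N)[C@@H](C(=O)OC)[C@H](CC/C(C)=C/C(=O)OC(C)(C)C)[C@@]2(C)C(=O)OCC[Si](C)(C)C)cc1OC
F7 | step 16 | incarvilline 4-nitrobenzoate | O=C(O[C@@H]1C[C@H]2[C@H](CN(C)C[C@@H]2C)[C@H]1C)c1ccc(cc1)[N+](=O)[O-]
F8 | step 16 | incarvilline, (4R,4aR,6R,7R,7aS)-2,4,7-trimethyloctahydro-1H-cyclopenta[c]pyridin-6-ol | O[C@@H]1C[C@H]2[C@H](CN(C)C[C@@H]2C)[C@H]1C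
F9 | step 16 | acid chloride of 27 | COCOc1ccc([C@@H]2[C@@H](C(=O)O[C@@H]3C[C@H]4[C@H](CN(C)C[C@@H]4C)[C@H]3C)[C@H](CC/C(C)=C/C(=O)OC(C)(C)C)[C@@]2(C)C(=O)Cl)cc1OC
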